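The data are calculated with constants of no real substance; scatter was added.

If the charge of solid substrate set the target per litre, the oak run would make it 2.24 times as fast as the ash run. Check that before you trust a percentage for the new flask.

| flask | solid substrate | reagent | remark | time |
|---|---|---|---|---|
| ash | 0.67 M | 2 M | run made earlier |  |
| oak | 1.5 M | 2 M | run made earlier |  |
| flask | 1.0 M | 2.00 M |  | 30 min |

| run | time / min | target / % | dissolved substrate / % |
|---|---|---|---|
| ash | 10.0 | 5.8 | 18.9 |
| ash | 20.0 | 11.9 | 18.9 |
| ash | 25.0 | 12.4 | 19.6 |
| ash | 40.0 | 17.5 | 19.9 |
| oak | 3.00 | 1.0 | 8.3 |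
| oak | 6.00 | 1.4 | 8.0 |
| oak | 15.0 | 3.6 | 8.1 |
| oak | 40.0 | 8.2 | 8.5 |

(scatter of a reading: 0.5 percentage points)

- as a solid, counted per litre of solution: solid substrate
- the earlier runs were read with a standard deviation of 0.5 percentage points
- at the start none of the solid substrate is in solution
- dissolved substrate means what is dissolved; the solid is not counted in it

- how much target there is at 30 min, in percent of the solid substrate charged
- concentration of dissolved substrate in solution at 30 min, in percent of saturation

Take the mean rate of target formation, the target in M at the last reading divided by its time, which replaces the bending curve by a straight line: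

ash: 0.00293 M min⁻¹
oak: 0.00307 M min⁻¹

Their ratio reads 1.05, far less than the ratio of charges, so the rate looks zero order in the solid charge. The last readings of [dissolved substrate] are 0.133 M and 0.128 M, a common ceiling, which is saturation. Carry their mean, 0.130 M, and the mean rate 0.00300 M min⁻¹. For the flask, my own reckoning is:

target = 0.00300 M min⁻¹ × 30 min = 0.0901 M, which is 9.01% of 1.0 M

The line errs low, because oak's mean over 15.0 min reads 0.00360 M min⁻¹, faster than over 40.0 min. That shorter mean gives 10.8%, so I expect a value between the two.

For the flask's solid to be gone by 30 min, what has left the solid would have to reach the whole charge. Yet saturation plus target, the two forms the readings show, take about 0.221 M of 1.0 M.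

The forecast gives 9.6% (8.8% to 10.4%) and 100% of saturation (96% to 103%), above my line, holding that "the rate depends on dissolved substrate and reagent, not on the solid charge".

The flask gives 9.82% of target and 98.7% of saturation.

    solid substrate ⇌ dissolved substrate, rate k1*(cs1 - [dissolved substrate]) while solid is left; crystals form when [dissolved substrate] > cs1 (solubility = 0.130 M, k = 0.0360 s⁻¹)
    dissolved substrate + reagent → target (k = 3.20 × 10⁻⁴ L mol⁻¹ s⁻¹)
    dissolved substrate + target → side product (k = 9.50 × 10⁻⁴ L mol⁻¹ s⁻¹)
    2 reagent → self-condensation product (k = 8.30 × 10⁻⁵ L mol⁻¹ s⁻¹)

At 30.0 min the flask makes target 4.05 times as fast as it uses it up, each step taken net. Its mean rate is 0.00327 M min⁻¹, above the carried 0.00300 M min⁻¹. Put that flask's mean rate into the neighbouring flask with 1.7 M of solid substrate and you get 5.77%; that neighbour held 5.78%.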